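Rings: A = the terminal 2,4-dihydroxyphenyl ketone ring, B = the para-phenylene ring on the ether oxygen, C = the 2,4-dihydroxy-5-aryloxyphenyl ketone ring, D = the 4-hydroxyphenyl ring; the five phenols are carried as methyl ethers.
Retrosynthesis: both carbonyl C–O bonds are cut first, each enone going back to a 1,3-diarylprop-2-yn-1-ol by 1,3-transposition of oxygen; this works because each carbonyl carbon sits on a ring with ortho- and para-oxygen (A, C) and each Cβ on a ring with para-oxygen (B, D), so both ends of each three-carbon unit are donor-stabilised.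
Further cuts: the C(sp)–C(aryl) bond on ring C (Sonogashira), the carbinol C–C(sp) bond next to ring B (acetylide addition) and the diaryl ether C–O bond (SNAr).
Forward: ether formation, iodination of ring C, acetylide addition, Sonogashira coupling, double rearrangement, global demethylation; all four benzene rings are bought and no ring is formed.
Stereochemistry: the target has no stereocentre; the two carbinol centres are made racemic and erased, and both E double bonds arise under thermodynamic control in the rearrangement.

Key step: step 6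

Remark: both carbinol centres are made racemic and the bis(propargylic alcohol) is carried forward as a mixture of racemic diastereomers, because the rearrangement destroys both centres; the terminal aryl alkyne of step 3 and the ethynyl Grignard solution of step 4 are taken as purchased.

Step 1
Reactants: 1 2,4-dimethoxyphenol; 2 4-fluorobenzaldehyde
Product: 3 4-(2,4-dimethoxyphenoxy)benzaldehyde
Conditions: K2CO3 (1.5 equiv), DMF, N2, 110 °C
Reagents that add atoms: none
Why: Nucleophilic aromatic substitution (SNAr), in which the para-formyl group stabilises the Meisenheimer adduct so that the phenoxide of 1 displaces fluoride, a routine way to 4-aryloxybenzaldehydes.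

Step 2
Reactants: 3 4-(2,4-dimethoxyphenoxy)benzaldehyde
Product: 4 4-(5-iodo-2,4-dimethoxyphenoxy)benzaldehyde
Conditions: NIS (1.05 equiv), TFA (10 mol%), MeCN, 0 °C → rt, dark
Reagents that add atoms: N-iodosuccinimide, O=C1CCC(=O)N1I
Why: Electrophilic aromatic iodination, directed to position 5 of the trioxygenated ring because that carbon is para to the 2-methoxy and ortho to the 4-methoxy group and unhindered, whereas position 3 is flanked by two methoxy groups and the formyl-bearing ring is deactivated.

Step 3
Reactants: 4 4-(5-iodo-2,4-dimethoxyphenoxy)benzaldehyde; 5 1-ethynyl-2,4-dimethoxybenzene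
Product: 7 3-(2,4-dimethoxyphenyl)-1-[4-(5-iodo-2,4-dimethoxyphenoxy)phenyl]prop-2-yn-1-ol (racemic), via lithium (2,4-dimethoxyphenyl)acetylide 6 (not isolated)
Conditions: 5 (1.2 equiv), n-BuLi (1.15 equiv), THF, −78 °C; then 4, −78 → 0 °C; sat. aq. NH4Cl
Reagents that add atoms: none
Why: 1,2-Addition of a lithium acetylide to an aryl aldehyde, with the alkyne kept in slight excess so that no butyllithium remains to exchange with the aryl iodide, which the acetylide itself leaves untouched at low temperature; the new carbinol centre is formed racemic, which is of no consequence.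

Step 4
Reactants: 8 4-methoxybenzaldehyde
Product: 9 1-(4-methoxyphenyl)prop-2-yn-1-ol (racemic)
Conditions: ethynylmagnesium bromide (1.2 equiv, 0.5 M in THF), THF, 0 °C → rt; sat. aq. NH4Cl
Reagents that add atoms: ethynylmagnesium bromide, C#C[Mg]Br
Why: Grignard addition of an alkynyl nucleophile to an aromatic aldehyde, which gives the racemic secondary propargylic alcohol.

Step 5
Reactants: 7 3-(2,4-dimethoxyphenyl)-1-[4-(5-iodo-2,4-dimethoxyphenoxy)phenyl]prop-2-yn-1-ol; 9 1-(4-methoxyphenyl)prop-2-yn-1-ol
Product: 10 3-(2,4-dimethoxyphenyl)-1-{4-[5-(3-hydroxy-3-(4-methoxyphenyl)prop-1-yn-1-yl)-2,4-dimethoxyphenoxy]phenyl}prop-2-yn-1-ol (mixture of racemic diastereomers)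
Conditions: 9 (1.3 equiv), PdCl2(PPh3)2 (3 mol%), CuI (5 mol%), Et3N/THF 1:1, degassed, rt → 45 °C
Reagents that add atoms: none
Why: Sonogashira coupling, in which zerovalent palladium formed in the flask inserts into the aryl C–I bond and the copper acetylide of 9 delivers the alkyne; free secondary propargylic alcohols are tolerated and the electron-rich aryl group on the new alkyne disfavours base-induced isomerisation to an enone.

Step 6
Reactants: 10 3-(2,4-dimethoxyphenyl)-1-{4-[5-(3-hydroxy-3-(4-methoxyphenyl)prop-1-yn-1-yl)-2,4-dimethoxyphenoxy]phenyl}prop-2-yn-1-ol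
Product: 13 (E)-1-(2,4-dimethoxyphenyl)-3-{4-[2,4-dimethoxy-5-((E)-3-(4-methoxyphenyl)prop-2-enoyl)phenoxy]phenyl}prop-2-en-1-one, via ring C mono-enone 11 (not isolated), via ring A mono-enone 12 (not isolated)
Conditions: Ph3PAuNTf2 (5 mol%), MeOH (2 equiv), H2O (2 equiv), toluene (0.05 M), rt → 50 °C
Reagents that add atoms: water, O
Why: Ph3PAuNTf2, a source of cationic monovalent gold, activates each alkyne while the benzylic hydroxyl ionises, which gives a propargyl–allenyl cation stabilised at the carbinol end by the para-oxygen of ring B or D and at the far end by the ortho- and para-methoxy groups of ring A or C; water (or methanol, later exchanged for water) adds at the alkyne carbon bound to ring A or C, and protodeauration followed by tautomerisation of the allenol gives the enone. The closest known reaction type is the Meyer–Schuster rearrangement of 1,3-diarylprop-2-yn-1-ols to chalcones under gold or Brønsted acid catalysis, run here at two sites of one molecule that may react in either order through the mono-enones 11 and 12. No ring is closed and no stereocentre is created: both racemic carbinol centres are destroyed, and each C=C should settle as the thermodynamically favoured E isomer because Z to E isomerisation is open under the conditions. The selectivity needed is regiochemical, since oxygen must end on the carbon attached to ring A or C instead of staying at the carbinol carbon, and the matched donor pattern secures it, because even direct Markovnikov hydration of the aryl alkyne would place oxygen on the same carbon and dehydrate to the same enone. The phenols are carried as methyl ethers because a methyl group on the ortho oxygen is not expected to migrate to the activated alkyne, so benzofuran formation should be avoided, and the dilution should suppress Friedel–Crafts capture of the cation by the electron-rich rings.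

Step 7
Reactants: 13 (E)-1-(2,4-dimethoxyphenyl)-3-{4-[2,4-dimethoxy-5-((E)-3-(4-methoxyphenyl)prop-2-enoyl)phenoxy]phenyl}prop-2-en-1-one
Product: 14 (E)-1-(2,4-dihydroxyphenyl)-3-{4-[2,4-dihydroxy-5-((E)-3-(4-hydroxyphenyl)prop-2-enoyl)phenoxy]phenyl}prop-2-en-1-one (EANPDB:ANAC_00012)
Conditions: BBr3 (10 equiv, 1 M in CH2Cl2), CH2Cl2, −78 °C → rt; then ice/H2O, 0 °C
Reagents that add atoms: none
Why: Lewis-acid cleavage of aryl methyl ethers with BBr3, a known way from methoxychalcones to hydroxychalcones, in which bromide attacks only the methyl carbons, so the diaryl ether, which offers no saturated carbon for substitution, should survive, while the cold aqueous quench limits closure of the 2'-hydroxy enones to flavanones.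

Compound list
1 | 2,4-dimethoxyphenol | COc1ccc(O)c(OC)c1 | starting material
2 | 4-fluorobenzaldehyde | O=Cc1ccc(F)cc1 | starting material
3 | 4-(2,4-dimethoxyphenoxy)benzaldehyde | O=Cc1ccc(Oc2ccc(OC)cc2OC)cc1 | intermediate
4 | 4-(5-iodo-2,4-dimethoxyphenoxy)benzaldehyde | O=Cc1ccc(Oc2cc(I)c(OC)cc2OC)cc1 | intermediate
5 | 1-ethynyl-2,4-dimethoxybenzene | C#Cc1ccc(OC)cc1OC | starting material
6 | lithium (2,4-dimethoxyphenyl)acetylide (not isolated) | [Li]C#Cc1ccc(OC)cc1OC | intermediate
7 | 3-(2,4-dimethoxyphenyl)-1-[4-(5-iodo-2,4-dimethoxyphenoxy)phenyl]prop-2-yn-1-ol (racemic) | OC(C#Cc1ccc(OC)cc1OC)c1ccc(Oc2cc(I)c(OC)cc2OC)cc1 | intermediate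
8 | 4-methoxybenzaldehyde | COc1ccc(C=O)cc1 | starting material
9 | 1-(4-methoxyphenyl)prop-2-yn-1-ol (racemic) | OC(C#C)c1ccc(OC)cc1 | intermediate
10 | 3-(2,4-dimethoxyphenyl)-1-{4-[5-(3-hydroxy-3-(4-methoxyphenyl)prop-1-yn-1-yl)-2,4-dimethoxyphenoxy]phenyl}prop-2-yn-1-ol (mixture of racemic diastereomers) | OC(C#Cc1ccc(OC)cc1OC)c1ccc(Oc2cc(C#CC(O)c3ccc(OC)cc3)c(OC)cc2OC)cc1 | intermediate
11 | (E)-1-{5-[4-(3-(2,4-dimethoxyphenyl)-1-hydroxyprop-2-yn-1-yl)phenoxy]-2,4-dimethoxyphenyl}-3-(4-methoxyphenyl)prop-2-en-1-one (racemic; ring C mono-enone; not isolated) | OC(C#Cc1ccc(OC)cc1OC)c1ccc(Oc2cc(C(=O)/C=C/c3ccc(OC)cc3)c(OC)cc2OC)cc1 | intermediate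
12 | (E)-1-(2,4-dimethoxyphenyl)-3-{4-[5-(3-hydroxy-3-(4-methoxyphenyl)prop-1-yn-1-yl)-2,4-dimethoxyphenoxy]phenyl}prop-2-en-1-one (racemic; ring A mono-enone; not isolated) | O=C(/C=C/c1ccc(Oc2cc(C#CC(O)c3ccc(OC)cc3)c(OC)cc2OC)cc1)c1ccc(OC)cc1OC | intermediate
13 | (E)-1-(2,4-dimethoxyphenyl)-3-{4-[2,4-dimethoxy-5-((E)-3-(4-methoxyphenyl)prop-2-enoyl)phenoxy]phenyl}prop-2-en-1-one | O=C(/C=C/c1ccc(Oc2cc(C(=O)/C=C/c3ccc(OC)cc3)c(OC)cc2OC)cc1)c1ccc(OC)cc1OC | intermediate
14 | (E)-1-(2,4-dihydroxyphenyl)-3-{4-[2,4-dihydroxy-5-((E)-3-(4-hydroxyphenyl)prop-2-enoyl)phenoxy]phenyl}prop-2-en-1-one | O=C(/C=C/c1ccc(Oc2cc(C(=O)/C=C/c3ccc(O)cc3)c(O)cc2O)cc1)c1ccc(O)cc1O | target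

Step count and risks
Total steps: 7. Longest linear sequence: 6 (steps 1, 2, 3, 5, 6, 7); step 4 is a one-step branch.

Steps most likely to fail:

Step 6. The doubly donor-stabilised propargyl cations may be intercepted by the electron-rich rings of a second molecule (Friedel–Crafts propargylation and oligomerisation), or the second site may stall after the first has rearranged. The fallback sets out from 10 and comes back at 13, delivering the oxygen intramolecularly instead of through a free cation and external water. Acetylation of 10 (Ac2O, Et3N, DMAP, CH2Cl2, 0 °C) should give 3-(2,4-dimethoxyphenyl)-1-{4-[5-(3-acetoxy-3-(4-methoxyphenyl)prop-1-yn-1-yl)-2,4-dimethoxyphenoxy]phenyl}prop-2-yn-1-yl acetate F1. Ph3PAuNTf2 in wet butan-2-one at rt should then trigger the known 1,3-acyloxy shift of each propargylic acetate to an allenyl acetate, whose hydrolysis in the same flask gives the E-enones of 13.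

Step 7. Ether cleavage may stop at the non-chelated methoxy groups, or the liberated 2'-hydroxy enones may close by acid-promoted oxa-Michael addition to flavanones. The fallback sets out from 13 and comes back at 14, accepting the ring closure and reversing it afterwards. Heating 13 in 48% aq. HBr/AcOH at reflux should cleave all five methyl ethers and close both units, giving 7-hydroxy-6-{4-[7-hydroxy-4-oxochroman-2-yl]phenoxy}-2-(4-hydroxyphenyl)chroman-4-one F2 as a mixture of stereoisomers. Treatment with aqueous KOH in EtOH at rt should open both flavanone rings by base-induced retro-oxa-Michael elimination to the chalcone phenoxides, and acidification at 0 °C should release 14.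

Step 5. Oxidative addition into the electron-rich, ortho-alkoxy aryl iodide may be slow, leaving the sensitive carbinol 9 to be consumed by copper-mediated oxidative dimerisation. The fallback sets out from 7 and comes back at 10, forming the bond to the carbinol carbon by acetylide addition instead of coupling a preformed carbinol. Coupling of 7 with ethynyltrimethylsilane in excess (PdCl2(PPh3)2, CuI, Et3N, 60 °C), which tolerates forcing conditions, should give 3-(2,4-dimethoxyphenyl)-1-{4-[2,4-dimethoxy-5-((trimethylsilyl)ethynyl)phenoxy]phenyl}prop-2-yn-1-ol F3. K2CO3 in MeOH should remove the silyl group to give 3-(2,4-dimethoxyphenyl)-1-[4-(5-ethynyl-2,4-dimethoxyphenoxy)phenyl]prop-2-yn-1-ol F4. Double deprotonation (n-BuLi, 2.1 equiv, THF, −78 °C) to the alkoxide–acetylide and addition of 4-methoxybenzaldehyde 8 should then give 10.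

Further compounds
F1 | step 6 | 3-(2,4-dimethoxyphenyl)-1-{4-[5-(3-acetoxy-3-(4-methoxyphenyl)prop-1-yn-1-yl)-2,4-dimethoxyphenoxy]phenyl}prop-2-yn-1-yl acetate (mixture of stereoisomers) | CC(=O)OC(C#Cc1ccc(OC)cc1OC)c1ccc(Oc2cc(C#CC(OC(C)=O)c3ccc(OC)cc3)c(OC)cc2OC)cc1
F2 | step 7 | 7-hydroxy-6-{4-[7-hydroxy-4-oxochroman-2-yl]phenoxy}-2-(4-hydroxyphenyl)chroman-4-one (mixture of stereoisomers) | O=C1CC(c2ccc(Oc3cc4C(=O)CC(c5ccc(O)cc5)Oc4cc3O)cc2)Oc2cc(O)ccc12
F3 | step 5 | 3-(2,4-dimethoxyphenyl)-1-{4-[2,4-dimethoxy-5-((trimethylsilyl)ethynyl)phenoxy]phenyl}prop-2-yn-1-ol (racemic) | OC(C#Cc1ccc(OC)cc1OC)c1ccc(Oc2cc(C#C[Si](C)(C)C)c(OC)cc2OC)cc1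
F4 | step 5 | 3-(2,4-dimethoxyphenyl)-1-[4-(5-ethynyl-2,4-dimethoxyphenoxy)phenyl]prop-2-yn-1-ol (racemic) | OC(C#Cc1ccc(OC)cc1OC)c1ccc(Oc2cc(C#C)c(OC)cc2OC)cc1
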